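## Plan

1. Retrosynthesis: the enal is taken back to an isopropenyl group (allylic oxidation) and the C5 side chain to an acetyl group (ester, carbinol, ketone). The dihydrofuran ring is then cut at O1–C7a and C2–C3 together, leaving a 5-acetyl-2-fluorobenzyl alcohol and the bis(isovalerate) acylal of methacrolein.
2. Enabling feature: O1 of the dihydrofuran ring stands para to C5 on the benzene ring, so a C5 acetyl group makes a C7a–F bond an SNAr site. C2 (alkenyl, O1) and C3 (aryl, isovalerate) form an anti-1,2-diol monoester, the product pattern of carbonyl α-acyloxyallylation, and the ester lies 1,2 to O1, so the acyl group can shuttle between the two oxygens.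
3. Forward: the acetyl group is put on the arene (step 1) and the acylal is made (step 2). One flask then joins C2 to C3, moves the isovaleryl group to the C3 oxygen and closes the dihydrofuran ring onto the benzene ring (step 3). Ketone reduction, esterification and a two-stage allylic oxidation finish the side chains (steps 4 to 7).
4. Stereochemistry: C2 and C3 (2R,3S, trans) come from the (R)-SEGPHOS-modified catalyst made from [Ir(cod)Cl]2 and a chair transition state in step 3. The side-chain carbinol (R) comes from asymmetric transfer hydrogenation in step 4, and the (R)-2-methylbutanoyl centre from the purchased acid.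

Key step: step 3

Assumption: (2R)-2-methylbutanoic acid is purchased as the single enantiomer, and the SEGPHOS antipode in step 3 is assigned by analogy with the parent acyloxyallylation, so its mirror image would be used should the sense of induction prove opposite.

## Route

Step 1
Reactants: 1 (5-bromo-2-fluorophenyl)methanol; 2 tributyl(1-ethoxyethenyl)stannane
Product: 4 1-[4-fluoro-3-(hydroxymethyl)phenyl]ethan-1-one, via enol ether 3 (not isolated)
Conditions: Pd(PPh3)4 (5 mol%), toluene, 100 °C; then 1 M HCl, THF, rt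
Reagents that add atoms: water (O), which supplies the carbonyl oxygen on hydrolysis
Why: Migita–Kosugi–Stille coupling of the aryl bromide with an acetyl-anion equivalent tolerates the free hydroxyl group, and acid hydrolysis of the enol ether should unveil the methyl ketone para to fluorine.

Step 2
Reactants: 5 2-methylprop-2-enal (methacrolein); 6 3-methylbutanoic anhydride
Product: 7 2-methylprop-2-ene-1,1-diyl bis(3-methylbutanoate)
Conditions: FeCl3 (2 mol%), BHT (trace), neat, 0 °C to rt
Reagents that add atoms: none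
Why: Lewis acid-catalysed acylal formation (geminal diacylation of the formyl group by an anhydride) is the normal course with enals, as in the known diacetate of methacrolein.

Step 3
Reactants: 4 1-[4-fluoro-3-(hydroxymethyl)phenyl]ethan-1-one; 7 2-methylprop-2-ene-1,1-diyl bis(3-methylbutanoate)
Product: 11 (2R,3S)-5-acetyl-2-(prop-1-en-2-yl)-2,3-dihydro-1-benzofuran-3-yl 3-methylbutanoate, via aldehyde 8 (not isolated), via allylic ester 9 (not isolated), via benzylic ester 10 (not isolated)
Conditions: [Ir(cod)Cl]2 (2.5 mol%), (R)-SEGPHOS (5 mol%), 4-chloro-3-nitrobenzoic acid (10 mol%), Cs2CO3 (20 mol%), 7 (1.3 equiv), THF, 90 °C; then Cs2CO3 (2.5 equiv), DMF, 60 °C, same flask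
Reagents that add atoms: none
Why: Proposed new method: the cyclometalated iridium C,O-benzoate formed from [Ir(cod)Cl]2, SEGPHOS and the nitrobenzoic acid should dehydrogenate the primary alcohol of 4 to aldehyde 8, pass through monovalent iridium to ionise acylal 7 to an (α-acyloxy)-2-methyl-π-allyl complex of trivalent iridium, and add its (E)-σ-allyl form to 8 through a closed chair transition state to give anti ester 9; carbonate then equilibrates 9 with 10 by 1,2 O-to-O acyl shift through a five-membered orthoester anion, and the C2 alkoxide of 10 displaces fluoride at C7a by addition–elimination through a Meisenheimer complex stabilised by the para acetyl group. The closest known reaction types are the iridium-catalysed, anti-diastereo- and enantioselective carbonyl α-acyloxyallylation with allylic gem-dicarboxylates run from the alcohol oxidation level, base-mediated vicinal acyl migration and intramolecular SNAr etherification of para-acyl fluoroarenes; new are the 2-methyl group on the donor and the merger of the three events in one flask. The dihydrofuran ring closes in the 5-exo-trig mode at the aromatic carbon. C2 and C3 are both set in the C–C bond formation, their anti relationship (trans in the ring) by the chair transition state of the (E)-σ-allyl and their absolute sense by the SEGPHOS ligand, and neither is touched afterwards because the acyl shift breaks only acyl–oxygen bonds and the SNAr only the aryl–fluorine bond. The step needs chemoselective dehydrogenation of the primary alcohol in the presence of the aryl ketone (kinetic preference of this catalyst class, no external reductant) and O-arylation by the C2 oxygen only, which the substrate secures because the C3 alkoxide of 9 could only close a four-membered ring while fluorine sits para to the acetyl group.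

Step 4
Reactants: 11 (2R,3S)-5-acetyl-2-(prop-1-en-2-yl)-2,3-dihydro-1-benzofuran-3-yl 3-methylbutanoate
Product: 12 (2R,3S)-5-[(1R)-1-hydroxyethyl]-2-(prop-1-en-2-yl)-2,3-dihydro-1-benzofuran-3-yl 3-methylbutanoate
Conditions: RuCl[(R,R)-TsDPEN](p-cymene) (1 mol%), HCO2H/Et3N (5:2), EtOAc, 30 °C
Reagents that add atoms: none
Why: Noyori–Ikariya asymmetric transfer hydrogenation of an aryl methyl ketone with the (R,R)-catalyst should deliver hydride to the Si face and give the (R)-carbinol (as acetophenone gives (R)-1-phenylethanol), while the esters and the 1,1-disubstituted alkene are inert to outer-sphere hydride transfer.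

Step 5
Reactants: 12 (2R,3S)-5-[(1R)-1-hydroxyethyl]-2-(prop-1-en-2-yl)-2,3-dihydro-1-benzofuran-3-yl 3-methylbutanoate; 13 (2R)-2-methylbutanoic acid
Product: 14 (1R)-1-[(2R,3S)-3-[(3-methylbutanoyl)oxy]-2-(prop-1-en-2-yl)-2,3-dihydro-1-benzofuran-5-yl]ethyl (2R)-2-methylbutanoate
Conditions: 13 (1.3 equiv), EDC·HCl (1.5 equiv), DMAP (0.1 equiv), CH2Cl2, 0 °C to rt
Reagents that add atoms: none
Why: Steglich esterification leaves the carbinol C–O bond intact, so (R) is retained, and low DMAP loading at 0 °C should limit ketene-type epimerisation of the α-centre of the acid.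

Step 6
Reactants: 14 (1R)-1-[(2R,3S)-3-[(3-methylbutanoyl)oxy]-2-(prop-1-en-2-yl)-2,3-dihydro-1-benzofuran-5-yl]ethyl (2R)-2-methylbutanoate
Product: 15 (1R)-1-[(2R,3S)-2-(3-hydroxyprop-1-en-2-yl)-3-[(3-methylbutanoyl)oxy]-2,3-dihydro-1-benzofuran-5-yl]ethyl (2R)-2-methylbutanoate
Conditions: SeO2 (0.5 equiv), t-BuOOH (3 equiv, in decane), CH2Cl2, 0 °C to rt
Reagents that add atoms: selenium dioxide (O=[Se]=O), which delivers the hydroxyl oxygen, and tert-butyl hydroperoxide (CC(C)(C)OO), which regenerates it
Why: Riley allylic oxidation (ene reaction at the terminal CH2, then [2,3]-sigmatropic shift) should hydroxylate the methyl group and return the double bond to its place, the methyl C–H being preferred over the tertiary, oxygen-deactivated C2–H as is known for isopropenyl-dihydrobenzofurans.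

Step 7
Reactants: 15 (1R)-1-[(2R,3S)-2-(3-hydroxyprop-1-en-2-yl)-3-[(3-methylbutanoyl)oxy]-2,3-dihydro-1-benzofuran-5-yl]ethyl (2R)-2-methylbutanoate
Product: 16 (1R)-1-[(2R,3S)-3-[(3-methylbutanoyl)oxy]-2-(3-oxoprop-1-en-2-yl)-2,3-dihydro-1-benzofuran-5-yl]ethyl (2R)-2-methylbutanoate
Conditions: MnO2 (activated, 15 equiv), CH2Cl2, rt
Reagents that add atoms: none
Why: Activated MnO2 oxidises the primary allylic alcohol chemoselectively to the 2-substituted acrolein and should leave the esters, the benzylic C–H bonds and all four stereocentres untouched.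

## Compound list

1 | (5-bromo-2-fluorophenyl)methanol | OCc1cc(Br)ccc1F | starting material
2 | tributyl(1-ethoxyethenyl)stannane | CCCC[Sn](CCCC)(CCCC)C(=C)OCC | starting material
3 | [5-(1-ethoxyethenyl)-2-fluorophenyl]methanol | C=C(OCC)c1ccc(F)c(CO)c1 | intermediate
4 | 1-[4-fluoro-3-(hydroxymethyl)phenyl]ethan-1-one | CC(=O)c1ccc(F)c(CO)c1 | intermediate
5 | 2-methylprop-2-enal (methacrolein) | C=C(C)C=O | starting material
6 | 3-methylbutanoic anhydride | CC(C)CC(=O)OC(=O)CC(C)C | starting material
7 | 2-methylprop-2-ene-1,1-diyl bis(3-methylbutanoate) | C=C(C)C(OC(=O)CC(C)C)OC(=O)CC(C)C | intermediate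
8 | 5-acetyl-2-fluorobenzaldehyde | CC(=O)c1ccc(F)c(C=O)c1 | intermediate
9 | (1S,2R)-1-(5-acetyl-2-fluorophenyl)-1-hydroxy-3-methylbut-3-en-2-yl 3-methylbutanoate | C=C(C)[C@@H](OC(=O)CC(C)C)[C@@H](O)c1cc(C(C)=O)ccc1F | intermediate
10 | (1S,2R)-1-(5-acetyl-2-fluorophenyl)-2-hydroxy-3-methylbut-3-en-1-yl 3-methylbutanoate | C=C(C)[C@@H](O)[C@@H](OC(=O)CC(C)C)c1cc(C(C)=O)ccc1F | intermediate
11 | (2R,3S)-5-acetyl-2-(prop-1-en-2-yl)-2,3-dihydro-1-benzofuran-3-yl 3-methylbutanoate | C=C(C)[C@H]1Oc2ccc(C(C)=O)cc2[C@@H]1OC(=O)CC(C)C | intermediate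
12 | (2R,3S)-5-[(1R)-1-hydroxyethyl]-2-(prop-1-en-2-yl)-2,3-dihydro-1-benzofuran-3-yl 3-methylbutanoate | C=C(C)[C@H]1Oc2ccc([C@@H](C)O)cc2[C@@H]1OC(=O)CC(C)C | intermediate
13 | (2R)-2-methylbutanoic acid | CC[C@@H](C)C(=O)O | starting material
14 | (1R)-1-[(2R,3S)-3-[(3-methylbutanoyl)oxy]-2-(prop-1-en-2-yl)-2,3-dihydro-1-benzofuran-5-yl]ethyl (2R)-2-methylbutanoate | C=C(C)[C@H]1Oc2ccc([C@@H](C)OC(=O)[C@H](C)CC)cc2[C@@H]1OC(=O)CC(C)C | intermediate
15 | (1R)-1-[(2R,3S)-2-(3-hydroxyprop-1-en-2-yl)-3-[(3-methylbutanoyl)oxy]-2,3-dihydro-1-benzofuran-5-yl]ethyl (2R)-2-methylbutanoate | C=C(CO)[C@H]1Oc2ccc([C@@H](C)OC(=O)[C@H](C)CC)cc2[C@@H]1OC(=O)CC(C)C | intermediate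
16 | (1R)-1-[(2R,3S)-3-[(3-methylbutanoyl)oxy]-2-(3-oxoprop-1-en-2-yl)-2,3-dihydro-1-benzofuran-5-yl]ethyl (2R)-2-methylbutanoate | C=C(C=O)[C@H]1Oc2ccc([C@@H](C)OC(=O)[C@H](C)CC)cc2[C@@H]1OC(=O)CC(C)C | target

## Step count and risks

Total steps: 7. Longest linear sequence: 6 (steps 1, 3, 4, 5, 6, 7).

**Step 3.** The 2-methyl-substituted acyloxyallyl donor may ionise or add slowly, and anti or facial selectivity may erode. Transfer hydrogenation may consume the aryl ketone. Intermolecular SNAr of the benzylic alcohol, acyl scrambling between molecules, or acylation of the C2 oxygen by excess acylal may compete with ring closure.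

The fallback uses known reactions only, sets out from 4 and comes back at 11. MnO2 in CH2Cl2 oxidises 4 to aldehyde 8, now isolated. 2-Methylprop-2-en-1-ol is protected (MOMCl, i-Pr2NEt) as 3-(methoxymethoxy)-2-methylprop-1-ene F1. F1 is lithiated at the oxygen-bearing carbon (s-BuLi, THF, −78 °C) and trapped with 2-isopropoxy-4,4,5,5-tetramethyl-1,3,2-dioxaborolane to give the (Z)-γ-alkoxyallylboronate 2-[(2Z)-3-(methoxymethoxy)-2-methylprop-2-en-1-yl]-4,4,5,5-tetramethyl-1,3,2-dioxaborolane F2. Chiral phosphoric acid-catalysed allylboration of 8 with F2 ((S)-TRIP, 5 mol%, toluene, −30 °C; chair transition state, Z reagent gives syn, Si-face attack expected by analogy) should give the syn alcohol 1-{4-fluoro-3-[(1R,2R)-1-hydroxy-2-(methoxymethoxy)-3-methylbut-3-en-1-yl]phenyl}ethan-1-one F3. Mitsunobu inversion at the benzylic carbinol with 3-methylbutanoic acid (PPh3, DIAD, toluene, 0 °C) should give the anti ester (1S,2R)-1-(5-acetyl-2-fluorophenyl)-2-(methoxymethoxy)-3-methylbut-3-en-1-yl 3-methylbutanoate F4. ZnBr2 and n-PrSH in CH2Cl2 at 0 °C remove the methoxymethyl group to give 10, and Cs2CO3 in DMF at 60 °C closes the ring to 11.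

**Step 6.** Hydrogen abstraction may occur at the tertiary C2–H instead of the methyl group, over-oxidation may follow, or acid may promote loss of isovaleric acid from C3 with aromatisation to the benzofuran.

The fallback sets out from 14 and comes back at 16. Ene-type chlorination of the isopropenyl group (NaOCl, CeCl3·7H2O, CH2Cl2/H2O, 0 °C) should give the allylic chloride (1R)-1-[(2R,3S)-2-(3-chloroprop-1-en-2-yl)-3-[(3-methylbutanoyl)oxy]-2,3-dihydro-1-benzofuran-5-yl]ethyl (2R)-2-methylbutanoate F5. Ganem oxidation (trimethylamine N-oxide, NaI cat., DMSO, rt) then converts the chloride directly into enal 16, bypassing 15 and selenium.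

**Step 2.** Cationic polymerisation or conjugate addition at the enal may outrun 1,2-diacylation, which is slower with the branched anhydride.

The fallback sets out from 4 and comes back at 11. Purchased 2-methylprop-2-ene-1,1-diyl diacetate (CC(=O)OC(OC(C)=O)C(C)=C) replaces 7 under the conditions of step 3. The acetate counterparts of 9 and 10, (1S,2R)-1-(5-acetyl-2-fluorophenyl)-1-hydroxy-3-methylbut-3-en-2-yl acetate F6 and (1S,2R)-1-(5-acetyl-2-fluorophenyl)-2-hydroxy-3-methylbut-3-en-1-yl acetate F7, should lead to (2R,3S)-5-acetyl-2-(prop-1-en-2-yl)-2,3-dihydro-1-benzofuran-3-yl acetate F8. K2CO3 in MeOH at 0 °C gives 1-[(2R,3S)-3-hydroxy-2-(prop-1-en-2-yl)-2,3-dihydro-1-benzofuran-5-yl]ethan-1-one F9, and anhydride 6 with DMAP and Et3N in CH2Cl2 acylates it to 11.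

## Further compounds

F1 | step 3 | 3-(methoxymethoxy)-2-methylprop-1-ene | C=C(C)COCOC
F2 | step 3 | 2-[(2Z)-3-(methoxymethoxy)-2-methylprop-2-en-1-yl]-4,4,5,5-tetramethyl-1,3,2-dioxaborolane | COCO/C=C(/C)CB1OC(C)(C)C(C)(C)O1
F3 | step 3 | 1-{4-fluoro-3-[(1R,2R)-1-hydroxy-2-(methoxymethoxy)-3-methylbut-3-en-1-yl]phenyl}ethan-1-one | C=C(C)[C@@H](OCOC)[C@H](O)c1cc(C(C)=O)ccc1F
F4 | step 3 | (1S,2R)-1-(5-acetyl-2-fluorophenyl)-2-(methoxymethoxy)-3-methylbut-3-en-1-yl 3-methylbutanoate | C=C(C)[C@@H](OCOC)[C@@H](OC(=O)CC(C)C)c1cc(C(C)=O)ccc1F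
F5 | step 6 | (1R)-1-[(2R,3S)-2-(3-chloroprop-1-en-2-yl)-3-[(3-methylbutanoyl)oxy]-2,3-dihydro-1-benzofuran-5-yl]ethyl (2R)-2-methylbutanoate | C=C(CCl)[C@H]1Oc2ccc([C@@H](C)OC(=O)[C@H](C)CC)cc2[C@@H]1OC(=O)CC(C)C
F6 | step 2 | (1S,2R)-1-(5-acetyl-2-fluorophenyl)-1-hydroxy-3-methylbut-3-en-2-yl acetate | C=C(C)[C@@H](OC(C)=O)[C@@H](O)c1cc(C(C)=O)ccc1F
F7 | step 2 | (1S,2R)-1-(5-acetyl-2-fluorophenyl)-2-hydroxy-3-methylbut-3-en-1-yl acetate | C=C(C)[C@@H](O)[C@@H](OC(C)=O)c1cc(C(C)=O)ccc1F
F8 | step 2 | (2R,3S)-5-acetyl-2-(prop-1-en-2-yl)-2,3-dihydro-1-benzofuran-3-yl acetate | C=C(C)[C@H]1Oc2ccc(C(C)=O)cc2[C@@H]1OC(C)=O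
F9 | step 2 | 1-[(2R,3S)-3-hydroxy-2-(prop-1-en-2-yl)-2,3-dihydro-1-benzofuran-5-yl]ethan-1-one | C=C(C)[C@H]1Oc2ccc(C(C)=O)cc2[C@@H]1O
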